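Ring A carries two different oxygens on neighbouring carbons, OH on C1 and the ring B aryloxy group on C2, with bromine on C3–C6. This is the pattern left when symmetric tetrabromobenzyne takes up an O-nucleophile and an electrophile across its strained bond. The route therefore cuts the C2–O ether bond and the C1–heteroatom bond (made as C1–B) across one aryne. In one operation, tetrabromobenzyne released from pentabromophenylmagnesium bromide adds bromomagnesium 2-bromophenoxide at C2, and the new C1–Mg bond is borylated with trimethyl borate. The precursors are hexabromobenzene as its mono-Grignard reagent and 2-bromophenol as its magnesium salt. Base-free peroxide oxidation of the boronic acid then gives the phenol.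

Key step: step 3

Remarks on the chemistry:
- Ring A is the perbrominated ring (C1 OH, C2 O-aryl, C3–C6 Br); ring B is the 2-bromophenyl ring.
- Only bromide-containing magnesium reagents are used. Any halide that adds back to the aryne then regenerates a pentabromophenyl species, and no chlorine can enter ring A.
- The boronic acid is oxidised without added base, because 2,6-disubstituted perhaloarylboronic acids lose boron rapidly once converted to boronate anions.

Step 1
Reactants: 1 2-bromophenol
Product: 2 bromomagnesium 2-bromophenoxide
Conditions: EtMgBr (1.0 equiv), THF, 0 °C; solution used directly
Reagents that add atoms: ethylmagnesium bromide, CC[Mg]Br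
Why: Deprotonation of a phenol by a Grignard reagent is an instantaneous acid–base reaction, and with one equivalent at 0 °C no bromine–magnesium exchange is expected on the electron-rich phenoxide ring.

Step 2
Reactants: 3 hexabromobenzene
Product: 4 pentabromophenylmagnesium bromide
Conditions: iPrMgBr (1.0 equiv), THF, −20 to 0 °C; solution kept at or below 0 °C
Reagents that add atoms: isopropylmagnesium bromide, CC(C)[Mg]Br
Why: Bromine–magnesium exchange on a perbrominated arene is driven by the stability of the perhaloaryl carbanion, one equivalent should stop at the mono-Grignard reagent, and pentahalophenyl Grignard reagents of this kind persist in cold THF.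

Step 3
Reactants: 2 bromomagnesium 2-bromophenoxide; 4 pentabromophenylmagnesium bromide; 5 trimethyl borate
Product: 9 [3,4,5,6-tetrabromo-2-(2-bromophenoxy)phenyl]boronic acid, via tetrabromobenzyne 6 (not isolated), via adduct arylmagnesium bromide 7 (not isolated), via trimethoxyborate complex 8 (not isolated)
Conditions: 2 (1.5 equiv) added to 4, THF, −20 °C, then warmed until quenched aliquots show 4 nearly consumed (expected between rt and 45 °C); B(OMe)3 (4 equiv), −40 → 0 °C; cold 1 M HCl
Reagents that add atoms: water, O
Why: Proposed new method: on warming, 4 should lose MgBr2 by beta-elimination to give aryne 6, the oxygen of 2 adds to one aryne carbon while magnesium passes to the neighbouring carbon to give 7, and 7 is captured at boron by trimethyl borate as ate complex 8, which acid hydrolyses to 9. The closest known reactions are the release of tetrahalobenzynes from pentahalophenyl-lithium or -magnesium reagents and the addition of magnesium thiolates and amides to magnesium-generated arynes followed by electrophilic quench of the new arylmagnesium; a phenoxide nucleophile with the C–Mg bond kept for borylation is the untested part. No ring is closed and no stereocentre is formed. Regiochemistry cannot go wrong because 6 is symmetric, so whichever carbon is attacked the oxygen at C2 and the boron at C1 end up flanked by Br at C3–C6. The selectivity needed is chemoselectivity: 7 must outlive 4, which is helped by 7 having one ortho bromide where 4 has two and by its inductively stabilising ortho aryloxy group, while the excess of 2 keeps the aryne away from carbon nucleophiles. The ring B bromine sits on an electron-rich ring and should not be exchanged by the stabilised aryl Grignard reagents at these temperatures.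

Step 4
Reactants: 9 [3,4,5,6-tetrabromo-2-(2-bromophenoxy)phenyl]boronic acid
Product: 10 3,4,5,6-tetrabromo-2-(2-bromophenoxy)phenol
Conditions: 30% aq. H2O2 (3 equiv), AcOH, THF, 0 °C → rt
Reagents that add atoms: hydrogen peroxide, OO
Why: Oxidation of an arylboronic acid to a phenol proceeds by peroxide addition to boron, aryl shift from boron to oxygen and hydrolysis of the borate ester; the acidic medium suppresses base-mediated protodeboronation, and the aryl bromides and the diaryl ether are inert to H2O2.

Compound list
1 | 2-bromophenol | Oc1ccccc1Br | starting material
2 | bromomagnesium 2-bromophenoxide | Br[Mg]Oc1ccccc1Br | intermediate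
3 | hexabromobenzene | Brc1c(Br)c(Br)c(Br)c(Br)c1Br | starting material
4 | pentabromophenylmagnesium bromide | Br[Mg]c1c(Br)c(Br)c(Br)c(Br)c1Br | intermediate
5 | trimethyl borate | COB(OC)OC | starting material
6 | 3,4,5,6-tetrabromobenzyne (3,4,5,6-tetrabromo-1,2-didehydrobenzene) | BrC1=C(Br)C(Br)=C(Br)C#C1 | intermediate
7 | [3,4,5,6-tetrabromo-2-(2-bromophenoxy)phenyl]magnesium bromide | Br[Mg]c1c(Br)c(Br)c(Br)c(Br)c1Oc1ccccc1Br | intermediate
8 | bromomagnesium [3,4,5,6-tetrabromo-2-(2-bromophenoxy)phenyl]trimethoxyborate | CO[B-](OC)(OC)c1c(Br)c(Br)c(Br)c(Br)c1Oc1ccccc1Br.[Mg+]Br | intermediate
9 | [3,4,5,6-tetrabromo-2-(2-bromophenoxy)phenyl]boronic acid | OB(O)c1c(Br)c(Br)c(Br)c(Br)c1Oc1ccccc1Br | intermediate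
10 | 3,4,5,6-tetrabromo-2-(2-bromophenoxy)phenol | Oc1c(Br)c(Br)c(Br)c(Br)c1Oc1ccccc1Br | target

Total step count: 4. Longest linear sequence: 3 steps (step 1 or step 2, then steps 3 and 4).

Steps most likely to fail

1. Step 3 (bears the label "Proposed new method:").
What may go wrong: adduct 7 loses a second MgBr2 at the temperature needed to break down 4. The mono-adduct is then drained into further arynes and oligomeric ethers before boron is added. The aryne may also be taken by carbon nucleophiles (4, or the ortho and para carbons of the phenoxide) instead of by oxygen.
Fallback, known chemistry only: it sets out from 2-bromophenol (1) and comes back to the route at arylmagnesium bromide 7.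
- Commercial 1,2,3,4-tetrabromobenzene is treated with (IO)2SO4 (from I2 and KIO3 in concentrated H2SO4) and then NaBr. This is the classical preparation of symmetrical polybrominated diaryliodonium salts and should give bis(2,3,4,5-tetrabromophenyl)iodonium bromide F1.
- Phenol 1 is O-arylated by F1 (NaOH, water/dioxane, 80 °C), the usual way to hindered polybrominated diaryl ethers, to give 1,2,3,4-tetrabromo-5-(2-bromophenoxy)benzene F2. The same ether results whether the aryl group is transferred at iodine or through tetrabromobenzyne formed by ortho-deprotonation of F1.
- The single ring A C–H of F2, flanked by Br and the aryloxy oxygen, is magnesiated with the magnesium amide TMPMgBr in THF at −20 °C, where a 2-bromoarylmagnesium should not eliminate. This gives 7, which is quenched with trimethyl borate (5) and worked up as in step 3.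

2. Step 4.
What may go wrong: protonolysis of the C1–B bond (protodeboronation) outruns the shift of the aryl group from boron to oxygen.
Fallback: it sets out from boronic acid 9 and comes back at target 10.
- The boron is given up on purpose: 9 is protodeboronated (aq. K2CO3, THF, 40 °C) to ether F2.
- F2 is magnesiated with TMPMgBr at −20 °C to 7.
- 7 is oxygenated directly with tert-butyl peroxybenzoate (THF, −20 → 0 °C; aq. HCl work-up), the known conversion of aryl Grignard reagents into aryl tert-butyl ethers. This should give 1,2,3,4-tetrabromo-5-(2-bromophenoxy)-6-tert-butoxybenzene F3.
- TFA in CH2Cl2 at rt removes the tert-butyl group and should deliver 10.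

3. Step 2.
What may go wrong: uneven exchange on the barely soluble solid leaves unreacted 3 beside doubly magnesiated material, or MgBr2 is lost early if the suspension is warmed to speed dissolution.
Fallback: it sets out from hexabromobenzene (3) and comes back at Grignard reagent 4.
- Bromine–lithium exchange with nBuLi in Et2O at −78 °C, the classical route to this carbanion, should give pentabromophenyllithium F4 cleanly even from a suspension.
- Transmetalation with MgBr2·OEt2 at −78 °C before any warming converts F4 into 4.

Further compounds
F1 | step 3 | bis(2,3,4,5-tetrabromophenyl)iodonium bromide | [Br-].Brc1c(Br)c(Br)c(Br)cc1[I+]c1cc(Br)c(Br)c(Br)c1Br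
F2 | step 3 | 1,2,3,4-tetrabromo-5-(2-bromophenoxy)benzene | Brc1ccccc1Oc1cc(Br)c(Br)c(Br)c1Br
F3 | step 4 | 1,2,3,4-tetrabromo-5-(2-bromophenoxy)-6-tert-butoxybenzene | CC(C)(C)Oc1c(Br)c(Br)c(Br)c(Br)c1Oc1ccccc1Br
F4 | step 2 | pentabromophenyllithium | [Li]c1c(Br)c(Br)c(Br)c(Br)c1Br
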